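Atom numbers follow the isochromene skeleton (C1, O2, C3, C4, C4a, C5, C6, C7, C8, C8a). Retrosynthesis cuts, in this order: the C7–O octanoate bond; O2–C3 (pyran ring) together with C5–C6 (ring A); C7–C8; C4–C4a.
Forward: methyl acetoacetate supplies C5–C4a–C8a–C8, bromoformylation adds C1, Sonogashira coupling adds C4–C3–heptyl, and the derived acid chloride acylates C7 of a lactic acid dioxolanone whose lactone carbonyl is the future C6.
Enabling feature: in the open chain C5 is the methyl γ-carbon of an alkylidene β-keto aldehyde (C8a carries C1=O and C8=O and is doubly bonded to C4a), C6 is an acylal carbonyl six atoms along (C5–C4a–C8a–C8–C7–C6), and the C1 oxygen lies five atoms from alkyne carbon C3.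
One base-triggered cascade therefore closes ring A at C5–C6, ejects the auxiliary as pivalaldehyde to free the C7 hydroxyl, and then closes the pyran ring at O2–C3; octanoylation ends the route.
Stereochemistry: C7 (R) is taken from (R)-lactic acid by self-regeneration of stereocentres (acylation of the cis-dioxolanone enolate anti to tert-butyl, net retention). C7 then has no α-hydrogen and C8a already bears C1, so ring A cannot racemize by tautomerism.

Key step: step 7

Assumption: the C4a=C8a alkene geometry of 6, 7, 9, 10, 11, 13 and 14 is left unassigned and mixtures are carried, because deprotonation at C5 in step 7 turns this bond into a freely rotating single bond.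

Step 1
Reactants: 1 (R)-lactic acid; 2 pivalaldehyde
Product: 3 (2R,5R)-2-tert-butyl-5-methyl-1,3-dioxolan-4-one (cis)
Conditions: cat. p-TsOH·H2O, cat. H2SO4, pentane, reflux with water separator; recrystallisation from pentane/Et2O at −78 °C
Reagents that add atoms: none
Why: Acid-catalysed acetalisation of the α-hydroxy acid under thermodynamic control should favour the cis isomer, whose acetal carbon is set by the lactate center and which crystallisation purifies (auxiliary for self-regeneration of stereocentres).

Step 2
Reactants: 4 methyl acetoacetate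
Product: 6 methyl 3-bromo-2-formylbut-2-enoate, via iminium bromide 5 (not isolated)
Conditions: PBr3, DMF, CHCl3, 0 to 60 °C; then aq. NaOAc, 0 °C
Reagents that add atoms: N,N-dimethylformamide CN(C)C=O; phosphorus tribromide BrP(Br)Br; water O
Why: Vilsmeier–Haack haloformylation should formylate the active methylene (future C8a) and exchange the enolised ketone oxygen for bromide, as in the known conversion of 4-hydroxycoumarin to 4-chloro-3-formylcoumarin, so that C1, C8a, C8, C4a and C5 are in place after hydrolysis of 5.

Step 3
Reactants: 6 methyl 3-bromo-2-formylbut-2-enoate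
Product: 7 methyl 3-bromo-2-(dimethoxymethyl)but-2-enoate
Conditions: MeOSiMe3 (2.2 equiv), Me3SiOTf (5 mol %), CH2Cl2, −78 °C; pyridine quench
Reagents that add atoms: methoxytrimethylsilane CO[Si](C)(C)C
Why: Acetalisation with the silyl ether and catalytic silyl triflate (Noyori conditions) masks the C1 aldehyde at low temperature without free methanol, which could displace the vinylogous acyl bromide.

Step 4
Reactants: 7 methyl 3-bromo-2-(dimethoxymethyl)but-2-enoate; 8 non-1-yne
Product: 9 methyl 2-(dimethoxymethyl)-3-methyldodec-2-en-4-ynoate
Conditions: PdCl2(PPh3)2 (3 mol %), CuI (5 mol %), Et3N, THF, 50 °C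
Reagents that add atoms: none
Why: Sonogashira coupling at the ester-activated β-bromoacrylate should form C4–C4a, the alkyne carbon bearing the heptyl chain becoming C3.

Step 5
Reactants: 9 methyl 2-(dimethoxymethyl)-3-methyldodec-2-en-4-ynoate
Product: 10 potassium 2-(dimethoxymethyl)-3-methyldodec-2-en-4-ynoate
Conditions: KOSiMe3 (1.2 equiv), THF, 23 to 40 °C; salt collected by filtration
Reagents that add atoms: potassium trimethylsilanolate C[Si](C)(C)[O-].[K+]
Why: Anhydrous silanolate cleavage of the hindered methyl ester should give the dry carboxylate salt directly and leave the acetal untouched.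

Step 6
Reactants: 10 potassium 2-(dimethoxymethyl)-3-methyldodec-2-en-4-ynoate; 3 (2R,5R)-2-tert-butyl-5-methyl-1,3-dioxolan-4-one
Product: 14 (2R,5S)-2-tert-butyl-5-(2-formyl-3-methyldodec-2-en-4-ynoyl)-5-methyl-1,3-dioxolan-4-one, via acid chloride 11 (not isolated), via lithium enolate 12 (not isolated), via dimethyl acetal 13 (not isolated)
Conditions: 10, (COCl)2 (1.05 equiv), CH2Cl2, 0 °C, then evaporation; 3, LiN(iPr)2 (1.05 equiv), THF, −78 °C; 11 in THF added at −78 °C, then −40 °C; then 1 M HCl, THF, 0 to 23 °C
Reagents that add atoms: water O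
Why: The carboxylate salt should give the acid chloride with (COCl)2 without release of HCl, Claisen-type C-acylation of the dioxolanone lithium enolate on the face anti to tert-butyl creates C7 with retention of the lactate configuration (self-regeneration of stereocentres), and dilute acid then hydrolyses the dimethyl acetal, which is far more labile than the acylal.

Step 7
Reactants: 14 (2R,5S)-2-tert-butyl-5-(2-formyl-3-methyldodec-2-en-4-ynoyl)-5-methyl-1,3-dioxolan-4-one
Product: 17 (7R)-3-heptyl-7-hydroxy-7-methyl-6H-isochromene-6,8(7H)-dione, via dienolate 15 (not isolated), via vinylogous acid anion 16 (not isolated)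
Conditions: DBU (1.5 equiv), DMAP (0.2 equiv), MeCN, 0 to 23 °C; then pH 5 citrate buffer
Reagents that add atoms: none
Why: DBU should remove a proton from the C5 methyl group, the γ-position of the alkylidene β-keto aldehyde, to give the cross-conjugated dienolate 15, in which rotation about C8a–C4a erases the alkene geometry; C5 then attacks the acylal carbonyl C6, the tetrahedral intermediate opens the dioxolanone, the hemiacetal alkoxide expels pivalaldehyde and proton transfer gives the vinylogous acid anion 16. The closest known reaction type is the vinylogous Claisen/Dieckmann acylation, in particular Dieckmann closure onto 1,3-dioxolan-4-one carbonyls as used for tetronic acids. Ring A closes in a 6-(enolendo)-exo-trig mode at C5–C6; the pyran ring then closes by 6-endo-dig addition of the C1 enolate oxygen to alkyne carbon C3, now the δ-position of the C6 dienone, which is the base-mediated cycloisomerization known for 2-alkynyl vinylogous acids of this class. No stereocenter is created: C7 was fixed in step 6, has no α-hydrogen, and C5 and C8a stay distinguishable because C8a carries C1. The step needs C-acylation at C5 in preference to attack by C8a or by the C1 enolate oxygen: C8a would give a four-membered ring, and a six-membered enol lactone formed at oxygen is an activated ester that DMAP should return to the C-acylated anion, the thermodynamic sink. Closure of a pyran through the C8 oxygen before ring A forms should be slow, because the alkyne of 15 is conjugated to an electron-rich dienolate and becomes an acceptor only in 16.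

Step 8
Reactants: 17 (7R)-3-heptyl-7-hydroxy-7-methyl-6H-isochromene-6,8(7H)-dione; 18 octanoyl chloride
Product: 19 (7R)-3-heptyl-7-methyl-6,8-dioxo-7,8-dihydro-6H-isochromen-7-yl octanoate
Conditions: Et3N (2 equiv), DMAP (10 mol %), CH2Cl2, 0 to 23 °C
Reagents that add atoms: none
Why: DMAP-catalysed acylation (Steglich-type acyl transfer) of the tertiary C7 hydroxyl, a standard last step for 7-hydroxy pyranoquinones of this class, leaves the quaternary stereocenter untouched.

Compound list
1 | (R)-lactic acid, (2R)-2-hydroxypropanoic acid | C[C@@H](O)C(=O)O | starting material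
2 | pivalaldehyde, 2,2-dimethylpropanal | CC(C)(C)C=O | starting material
3 | (2R,5R)-2-tert-butyl-5-methyl-1,3-dioxolan-4-one, cis | C[C@H]1O[C@@H](C(C)(C)C)OC1=O | intermediate
4 | methyl acetoacetate | COC(=O)CC(C)=O | starting material
5 | N-[3-bromo-2-(methoxycarbonyl)but-2-en-1-ylidene]-N-methylmethanaminium bromide | COC(=O)C(C=[N+](C)C)=C(C)Br.[Br-] | intermediate (not isolated)
6 | methyl 3-bromo-2-formylbut-2-enoate, geometry unassigned | COC(=O)C(C=O)=C(C)Br | intermediate
7 | methyl 3-bromo-2-(dimethoxymethyl)but-2-enoate | COC(=O)C(C(OC)OC)=C(C)Br | intermediate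
8 | non-1-yne | CCCCCCCC#C | starting material
9 | methyl 2-(dimethoxymethyl)-3-methyldodec-2-en-4-ynoate | CCCCCCCC#CC(C)=C(C(OC)OC)C(=O)OC | intermediate
10 | potassium 2-(dimethoxymethyl)-3-methyldodec-2-en-4-ynoate | CCCCCCCC#CC(C)=C(C(OC)OC)C(=O)[O-].[K+] | intermediate
11 | 2-(dimethoxymethyl)-3-methyldodec-2-en-4-ynoyl chloride | CCCCCCCC#CC(C)=C(C(OC)OC)C(Cl)=O | intermediate (not isolated)
12 | lithium (2R)-2-tert-butyl-5-methyl-1,3-dioxol-4-olate | CC1=C([O-])O[C@H](C(C)(C)C)O1.[Li+] | intermediate (not isolated)
13 | (2R,5S)-2-tert-butyl-5-[2-(dimethoxymethyl)-3-methyldodec-2-en-4-ynoyl]-5-methyl-1,3-dioxolan-4-one | CCCCCCCC#CC(C)=C(C(OC)OC)C(=O)[C@]1(C)O[C@@H](C(C)(C)C)OC1=O | intermediate (not isolated)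
14 | (2R,5S)-2-tert-butyl-5-(2-formyl-3-methyldodec-2-en-4-ynoyl)-5-methyl-1,3-dioxolan-4-one | CCCCCCCC#CC(C)=C(C=O)C(=O)[C@]1(C)O[C@@H](C(C)(C)C)OC1=O | intermediate
15 | DBU-H+ salt of the C5-deprotonated dienolate of 14 | CCCCCCCC#CC(=C)C(C=O)=C([O-])[C@]1(C)O[C@@H](C(C)(C)C)OC1=O.C1CCC2=[NH+]CCCN2CC1 | intermediate (not isolated)
16 | DBU-H+ salt of the enolate of (2R)-2-hydroxy-4-(hydroxymethylidene)-2-methyl-5-(non-1-yn-1-yl)cyclohex-5-ene-1,3-dione | O[C@]1(C)C(=O)C=C(C#CCCCCCCC)C(=C[O-])C1=O.C1CCC2=[NH+]CCCN2CC1 | intermediate (not isolated)
17 | (7R)-3-heptyl-7-hydroxy-7-methyl-6H-isochromene-6,8(7H)-dione | O[C@]1(C)C(=O)C=C2C=C(CCCCCCC)OC=C2C1=O | intermediate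
18 | octanoyl chloride | CCCCCCCC(=O)Cl | starting material
19 | (7R)-3-heptyl-7-methyl-6,8-dioxo-7,8-dihydro-6H-isochromen-7-yl octanoate | CCCCCCCC(=O)O[C@]1(C)C(=O)C=C2C=C(CCCCCCC)OC=C2C1=O | target

Total steps: 8. Longest linear sequence: 7 (steps 2 to 8); step 1 is the auxiliary branch.

Steps most likely to fail

Step 7. Carbon–carbon bond formation by the stabilised, delocalised dienolate may be too slow, so that acyl transfer to the enolate oxygen, attack of the amidine on the acylal, or closure of a pyran through the C8 oxygen takes over. The fallback separates the two ring closures and uses a hard lithium dienolate on the acetal. It sets out from 13, taken from step 6 by a neutral NH4Cl quench in place of the acid treatment. LiN(SiMe3)2 (2.5 equiv) in THF at −78 to −20 °C deprotonates the C5 methyl, which is γ to the C8 ketone only, and oxygen attack on C6 would now need a four-membered ring. Ring A closes by the same Dieckmann-type acylation with loss of pivalaldehyde, and work-up with 1 M HCl in THF hydrolyses the acetal to the monocyclic vinylogous acid (2R)-2-hydroxy-4-(hydroxymethylidene)-2-methyl-5-(non-1-yn-1-yl)cyclohex-5-ene-1,3-dione F1. F1 is then cycloisomerised in MeCN with aqueous KH2PO4/K2HPO4 buffer (pH 7.2), or with catalytic Au(OAc)3 in CF3CO2H/1,2-dichloroethane, the established closure for this substrate class. The fallback comes back to the route at 17.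

Step 6. Addition of the tertiary enolate to the fully substituted, hindered acid chloride may be slow, leaving room for proton transfer from the γ-methyl group (ketene formation) or for O-acylation of the enolate. The fallback replaces acylation by aldol addition and oxidation. It sets out from 9. Reduction with iBu2AlH in CH2Cl2 at −78 °C gives 2-(dimethoxymethyl)-3-methyldodec-2-en-4-yn-1-ol F2, and MnO2 in CH2Cl2 oxidises it to 2-(dimethoxymethyl)-3-methyldodec-2-en-4-ynal F3. Aldol addition of enolate 12 (from 3 as in step 6) to this small sp2 electrophile at −78 °C, again anti to tert-butyl, gives (2R,5S)-2-tert-butyl-5-[2-(dimethoxymethyl)-1-hydroxy-3-methyldodec-2-en-4-yn-1-yl]-5-methyl-1,3-dioxolan-4-one F4 as a carbinol mixture. Dess–Martin periodinane with NaHCO3 in CH2Cl2 oxidises F4 to 13, where the fallback comes back to the route; the acid treatment of step 6 then gives 14.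

Step 2. Bromoformylation of the acyclic β-keto ester may stop at simple oxygen-to-bromine exchange or go on to a second formylation at the methyl group. The fallback builds the enyne first and adds C1 by enolate chemistry. It sets out from 8. Addition of 8 across commercial methyl but-2-ynoate with catalytic Pd(OAc)2 and tris(2,6-dimethoxyphenyl)phosphine in THF at 23 °C gives methyl (2E)-3-methyldodec-2-en-4-ynoate F5. Its dienolate, made with LiN(iPr)2 in THF/DMPU at −78 °C, is formylated at the α-carbon with methyl formate, and return of conjugation gives methyl 2-formyl-3-methyldodec-2-en-4-ynoate F6. Acetalisation under the conditions of step 3 brings the fallback back to the route at 9.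

Further compounds
F1 | step 7 | (2R)-2-hydroxy-4-(hydroxymethylidene)-2-methyl-5-(non-1-yn-1-yl)cyclohex-5-ene-1,3-dione | O[C@]1(C)C(=O)C=C(C#CCCCCCCC)C(=CO)C1=O
F2 | step 6 | 2-(dimethoxymethyl)-3-methyldodec-2-en-4-yn-1-ol | CCCCCCCC#CC(C)=C(CO)C(OC)OC
F3 | step 6 | 2-(dimethoxymethyl)-3-methyldodec-2-en-4-ynal | CCCCCCCC#CC(C)=C(C=O)C(OC)OC
F4 | step 6 | (2R,5S)-2-tert-butyl-5-[2-(dimethoxymethyl)-1-hydroxy-3-methyldodec-2-en-4-yn-1-yl]-5-methyl-1,3-dioxolan-4-one | CCCCCCCC#CC(C)=C(C(OC)OC)C(O)[C@]1(C)O[C@@H](C(C)(C)C)OC1=O
F5 | step 2 | methyl (2E)-3-methyldodec-2-en-4-ynoate | CCCCCCCC#C/C(C)=C/C(=O)OC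
F6 | step 2 | methyl 2-formyl-3-methyldodec-2-en-4-ynoate | CCCCCCCC#CC(C)=C(C=O)C(=O)OC
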